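**Retrosynthetic overview**
1. C-7 hydroxyl: last C–O bond, by oxidation of the kinetic dienone enolate on the face away from the angular methyl.
2. Ester: alkyl C–O bond by Mitsunobu inversion of the C-2-epimeric dienone alcohol with the dienoic acid, which sets C-2.
3. Ring B: intramolecular aldol condensation of a 3-oxobutyl chain onto the ring A enone.
4. Ring A with C-1, C-2 and quaternary C-8a: one catalytic enantioselective endo Diels–Alder of tiglaldehyde with (1E,3E)-1-acetoxy-4-silyloxybutadiene (key step, in place of a Robinson annulation on a dimethylcyclohexanone).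
5. Ring order: ring A first (cycloaddition), ring B second (aldol). Side-chain acid by vinylogous Horner–Wadsworth–Emmons from (S)-2-hydroxy-2-methylbutanoic acid.

Assumption: (S)-2-hydroxy-2-methylbutanoic acid and (1E,3E)-buta-1,3-diene-1,4-diyl diacetate are bought as such; the catalyst enantiomer in step 2 is assigned from the formyl C–H···O binding model and is the least certain stereochemical call in the route.

**Step 1**
Reactants: 1 (1E,3E)-buta-1,3-diene-1,4-diyl diacetate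
Product: 3 (1E,3E)-4-[(tert-butyldimethylsilyl)oxy]buta-1,3-dien-1-yl acetate, via lithium dienolate 2 (not isolated)
Conditions: MeLi (2.0 equiv), THF, −78 °C; TBSCl (1.05 equiv), DMPU, −78 → 0 °C; aq NH4Cl
Reagents that add atoms: tert-butyldimethylsilyl chloride, CC(C)(C)[Si](C)(C)Cl
Why: Enol-ester cleavage by MeLi (House enolate generation) opens one acetate only, because the dienolate formed deactivates the second acetate by conjugation, and O-silylation keeps the E,E geometry.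

**Step 2**
Reactants: 3 (1E,3E)-4-[(tert-butyldimethylsilyl)oxy]buta-1,3-dien-1-yl acetate; 4 (E)-2-methylbut-2-enal
Product: 5 (1R,4S,5R,6R)-4-[(tert-butyldimethylsilyl)oxy]-5-formyl-5,6-dimethylcyclohex-2-en-1-yl acetate
Conditions: (R)-1-(2-methylphenyl)-3,3-diphenyltetrahydro-1H,3H-pyrrolo[1,2-c][1,3,2]oxazaborole (20 mol %), (CF3SO2)2NH (20 mol %), CH2Cl2, −78 → −40 °C; Et3N quench
Reagents that add atoms: none
Why: Catalytic enantioselective Diels–Alder reaction in which the silyloxy terminus (stronger donor) bonds to C-2 of the enal, the E-enal fixes the two methyls cis, the endo transition state puts both oxygens cis to the formyl group, and the formyl C–H···O-bound s-trans enal on the oxazaborolidinium cation is attacked on its Si face at C-2, so all four centres form in one step.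

**Step 3**
Reactants: 5 (1R,4S,5R,6R)-4-[(tert-butyldimethylsilyl)oxy]-5-formyl-5,6-dimethylcyclohex-2-en-1-yl acetate; 6 1-(triphenyl-λ5-phosphanylidene)propan-2-one
Product: 7 (1R,4S,5R,6R)-4-[(tert-butyldimethylsilyl)oxy]-5,6-dimethyl-5-[(1E)-3-oxobut-1-en-1-yl]cyclohex-2-en-1-yl acetate
Conditions: toluene, 100 °C
Reagents that add atoms: none
Why: Wittig olefination with a stabilised ylide gives the E-enone, and the aldehyde has no α-hydrogen so the quaternary centre cannot epimerise.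

**Step 4**
Reactants: 7 (1R,4S,5R,6R)-4-[(tert-butyldimethylsilyl)oxy]-5,6-dimethyl-5-[(1E)-3-oxobut-1-en-1-yl]cyclohex-2-en-1-yl acetate
Product: 8 (1R,4S,5R,6R)-4-[(tert-butyldimethylsilyl)oxy]-5,6-dimethyl-5-(3-oxobutyl)cyclohex-2-en-1-yl acetate
Conditions: [(Ph3P)CuH]6 (0.4 equiv), H2O (3 equiv), toluene/THF, rt; aq NH4Cl
Reagents that add atoms: none
Why: Copper hydride conjugate reduction saturates only the enone C=C and leaves the isolated ring alkene, the acetate and the silyl ether untouched.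

**Step 5**
Reactants: 8 (1R,4S,5R,6R)-4-[(tert-butyldimethylsilyl)oxy]-5,6-dimethyl-5-(3-oxobutyl)cyclohex-2-en-1-yl acetate
Product: 9 (1R,4S,5R,6R)-4-hydroxy-5,6-dimethyl-5-(3-oxobutyl)cyclohex-2-en-1-yl acetate
Conditions: HF·pyridine, pyridine, THF, 0 °C → rt
Reagents that add atoms: none
Why: Fluoride desilylation frees the allylic alcohol while the acetate keeps the other oxygen distinct.

**Step 6**
Reactants: 9 (1R,4S,5R,6R)-4-hydroxy-5,6-dimethyl-5-(3-oxobutyl)cyclohex-2-en-1-yl acetate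
Product: 10 (1R,5R,6R)-5,6-dimethyl-4-oxo-5-(3-oxobutyl)cyclohex-2-en-1-yl acetate
Conditions: Dess–Martin periodinane, CH2Cl2, 0 °C → rt
Reagents that add atoms: none
Why: Dess–Martin oxidation of the allylic alcohol gives the ring A enone, whose α-carbon is quaternary and so configurationally fixed.

**Step 7**
Reactants: 10 (1R,5R,6R)-5,6-dimethyl-4-oxo-5-(3-oxobutyl)cyclohex-2-en-1-yl acetate
Product: 12 (1R,2R,8aR)-1,8a-dimethyl-6-oxo-1,2,6,7,8,8a-hexahydronaphthalen-2-yl acetate, via aldol adduct 11 (not isolated)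
Conditions: pyrrolidine (0.3 equiv), AcOH (0.3 equiv), toluene, 70 °C
Reagents that add atoms: none
Why: Enamine-mediated intramolecular aldol condensation of the methyl ketone onto the enone carbonyl closes ring B, and dehydration of the tertiary allylic alcohol gives the linear dienone under conditions too mild to isomerise the γ-acetoxy enone.

**Step 8**
Reactants: 12 (1R,2R,8aR)-1,8a-dimethyl-6-oxo-1,2,6,7,8,8a-hexahydronaphthalen-2-yl acetate
Product: 13 (4aR,5R,6R)-6-hydroxy-4a,5-dimethyl-4,4a,5,6-tetrahydronaphthalen-2(3H)-one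
Conditions: K2CO3 (0.2 equiv), MeOH, 0 °C
Reagents that add atoms: none
Why: Mild transesterification removes the acetate by acyl–oxygen cleavage, so the carbinol configuration is unchanged.

**Step 9**
Reactants: 14 (S)-2-hydroxy-2-methylbutanoic acid
Product: 15 methyl (S)-2-hydroxy-2-methylbutanoate
Conditions: MeOH, H2SO4 (cat.), reflux
Reagents that add atoms: methanol, CO
Why: Fischer esterification, with the tertiary stereocentre not involved.

**Step 10**
Reactants: 15 methyl (S)-2-hydroxy-2-methylbutanoate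
Product: 16 methyl (S)-2-methyl-2-[(triethylsilyl)oxy]butanoate
Conditions: TESOTf, 2,6-lutidine, CH2Cl2, 0 °C
Reagents that add atoms: triethylsilyl trifluoromethanesulfonate, CC[Si](CC)(CC)OS(=O)(=O)C(F)(F)F
Why: Silyl triflate silylation is strong enough for the hindered tertiary alcohol.

**Step 11**
Reactants: 16 methyl (S)-2-methyl-2-[(triethylsilyl)oxy]butanoate
Product: 17 (S)-2-methyl-2-[(triethylsilyl)oxy]butanal
Conditions: i-Bu2AlH (1.1 equiv), CH2Cl2, −78 °C; aq potassium sodium tartrate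
Reagents that add atoms: none
Why: Low-temperature half-reduction of the α-silyloxy ester stops at the aldehyde, which has no α-hydrogen and cannot racemise.

**Step 12**
Reactants: 17 (S)-2-methyl-2-[(triethylsilyl)oxy]butanal; 18 ethyl (2E)-4-(diethoxyphosphoryl)but-2-enoate
Product: 20 ethyl (2E,4E,6S)-6-methyl-6-[(triethylsilyl)oxy]octa-2,4-dienoate, via lithiated phosphonate 19 (not isolated)
Conditions: LiN(SiMe3)2, THF, −78 °C; then 17, −78 → 0 °C
Reagents that add atoms: none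
Why: Vinylogous Horner–Wadsworth–Emmons olefination gives the E,E-dienoate, with the bulky α-branched aldehyde reinforcing E selectivity at the new double bond.

**Step 13**
Reactants: 20 ethyl (2E,4E,6S)-6-methyl-6-[(triethylsilyl)oxy]octa-2,4-dienoate
Product: 21 (2E,4E,6S)-6-methyl-6-[(triethylsilyl)oxy]octa-2,4-dienoic acid
Conditions: LiOH, THF/MeOH/H2O, rt; AcOH to pH 5
Reagents that add atoms: lithium hydroxide, [Li+].[OH-]
Why: Saponification of the ethyl ester, with the tertiary silyl ether stable to hydroxide and to the weakly acidic work-up.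

**Step 14**
Reactants: 13 (4aR,5R,6R)-6-hydroxy-4a,5-dimethyl-4,4a,5,6-tetrahydronaphthalen-2(3H)-one; 21 (2E,4E,6S)-6-methyl-6-[(triethylsilyl)oxy]octa-2,4-dienoic acid
Product: 22 (1R,2S,8aR)-1,8a-dimethyl-6-oxo-1,2,6,7,8,8a-hexahydronaphthalen-2-yl (2E,4E,6S)-6-methyl-6-[(triethylsilyl)oxy]octa-2,4-dienoate
Conditions: PPh3, DIAD, toluene, 0 °C → rt
Reagents that add atoms: none
Why: Mitsunobu esterification displaces the activated allylic oxygen by the carboxylate with clean SN2 inversion, which turns the (2R) carbinol from the endo cycloaddition into the required (2S) ester cis to both methyls, reacting through the conformer with a pseudoaxial leaving group that has no antiperiplanar hydrogen for elimination.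

**Step 15**
Reactants: 22 (1R,2S,8aR)-1,8a-dimethyl-6-oxo-1,2,6,7,8,8a-hexahydronaphthalen-2-yl (2E,4E,6S)-6-methyl-6-[(triethylsilyl)oxy]octa-2,4-dienoate
Product: 24 (1R,2S,7R,8aR)-7-hydroxy-1,8a-dimethyl-6-oxo-1,2,6,7,8,8a-hexahydronaphthalen-2-yl (2E,4E,6S)-6-methyl-6-[(triethylsilyl)oxy]octa-2,4-dienoate, via sodium enolate 23 (not isolated)
Conditions: NaN(SiMe3)2 (1.1 equiv), THF, −78 °C; 2-(phenylsulfonyl)-3-phenyloxaziridine, −78 °C; aq NH4Cl
Reagents that add atoms: 2-(phenylsulfonyl)-3-phenyloxaziridine, O=S(=O)(N1OC1c1ccccc1)c1ccccc1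
Why: Kinetic deprotonation gives the cross-conjugated C-7 enolate, and Davis oxaziridine hydroxylation occurs on the face opposite the axial angular methyl, which sets the equatorial (7R) alcohol.

**Step 16**
Reactants: 24 (1R,2S,7R,8aR)-7-hydroxy-1,8a-dimethyl-6-oxo-1,2,6,7,8,8a-hexahydronaphthalen-2-yl (2E,4E,6S)-6-methyl-6-[(triethylsilyl)oxy]octa-2,4-dienoate
Product: 25 (1R,2S,7R,8aR)-7-hydroxy-1,8a-dimethyl-6-oxo-1,2,6,7,8,8a-hexahydronaphthalen-2-yl (2E,4E,6S)-6-hydroxy-6-methylocta-2,4-dienoate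
Conditions: HF·pyridine, pyridine, THF, 0 °C
Reagents that add atoms: none
Why: Buffered fluoride desilylation frees the tertiary alcohol without touching the α-ketol, the dienone or the allylic ester.

**Compound list**
1 | (1E,3E)-buta-1,3-diene-1,4-diyl diacetate | CC(=O)O/C=C/C=C/OC(C)=O | starting material
2 | lithium (1E,3E)-4-acetoxybuta-1,3-dien-1-olate | [Li+].[O-]/C=C/C=C/OC(C)=O | intermediate
3 | (1E,3E)-4-[(tert-butyldimethylsilyl)oxy]buta-1,3-dien-1-yl acetate | CC(=O)O/C=C/C=C/O[Si](C)(C)C(C)(C)C | intermediate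
4 | (E)-2-methylbut-2-enal (tiglaldehyde) | C/C=C(\C)C=O | starting material
5 | (1R,4S,5R,6R)-4-[(tert-butyldimethylsilyl)oxy]-5-formyl-5,6-dimethylcyclohex-2-en-1-yl acetate | CC(=O)O[C@@H]1C=C[C@H](O[Si](C)(C)C(C)(C)C)[C@](C)(C=O)[C@H]1C | intermediate
6 | 1-(triphenyl-λ5-phosphanylidene)propan-2-one | CC(=O)C=P(c1ccccc1)(c1ccccc1)c1ccccc1 | starting material
7 | (1R,4S,5R,6R)-4-[(tert-butyldimethylsilyl)oxy]-5,6-dimethyl-5-[(1E)-3-oxobut-1-en-1-yl]cyclohex-2-en-1-yl acetate | CC(=O)O[C@@H]1C=C[C@H](O[Si](C)(C)C(C)(C)C)[C@](C)(/C=C/C(C)=O)[C@H]1C | intermediate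
8 | (1R,4S,5R,6R)-4-[(tert-butyldimethylsilyl)oxy]-5,6-dimethyl-5-(3-oxobutyl)cyclohex-2-en-1-yl acetate | CC(=O)O[C@@H]1C=C[C@H](O[Si](C)(C)C(C)(C)C)[C@](C)(CCC(C)=O)[C@H]1C | intermediate
9 | (1R,4S,5R,6R)-4-hydroxy-5,6-dimethyl-5-(3-oxobutyl)cyclohex-2-en-1-yl acetate | CC(=O)O[C@@H]1C=C[C@H](O)[C@](C)(CCC(C)=O)[C@H]1C | intermediate
10 | (1R,5R,6R)-5,6-dimethyl-4-oxo-5-(3-oxobutyl)cyclohex-2-en-1-yl acetate | CC(=O)O[C@@H]1C=CC(=O)[C@](C)(CCC(C)=O)[C@H]1C | intermediate
11 | (1R,2R,8aR)-4a-hydroxy-1,8a-dimethyl-6-oxo-1,2,4a,5,6,7,8,8a-octahydronaphthalen-2-yl acetate (C-4a configuration not assigned) | CC(=O)O[C@@H]1C=CC2(O)CC(=O)CC[C@]2(C)[C@H]1C | intermediate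
12 | (1R,2R,8aR)-1,8a-dimethyl-6-oxo-1,2,6,7,8,8a-hexahydronaphthalen-2-yl acetate | CC(=O)O[C@@H]1C=CC2=CC(=O)CC[C@]2(C)[C@H]1C | intermediate
13 | (4aR,5R,6R)-6-hydroxy-4a,5-dimethyl-4,4a,5,6-tetrahydronaphthalen-2(3H)-one | O[C@@H]1C=CC2=CC(=O)CC[C@]2(C)[C@H]1C | intermediate
14 | (S)-2-hydroxy-2-methylbutanoic acid | CC[C@](C)(O)C(O)=O | starting material
15 | methyl (S)-2-hydroxy-2-methylbutanoate | CC[C@](C)(O)C(=O)OC | intermediate
16 | methyl (S)-2-methyl-2-[(triethylsilyl)oxy]butanoate | CC[C@](C)(O[Si](CC)(CC)CC)C(=O)OC | intermediate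
17 | (S)-2-methyl-2-[(triethylsilyl)oxy]butanal | CC[C@](C)(O[Si](CC)(CC)CC)C=O | intermediate
18 | ethyl (2E)-4-(diethoxyphosphoryl)but-2-enoate | CCOC(=O)/C=C/CP(=O)(OCC)OCC | starting material
19 | lithium salt of ethyl (2E)-4-(diethoxyphosphoryl)but-2-enoate (C-4 anion) | [Li+].CCOC(=O)/C=C/[CH-]P(=O)(OCC)OCC | intermediate
20 | ethyl (2E,4E,6S)-6-methyl-6-[(triethylsilyl)oxy]octa-2,4-dienoate | CC[C@](C)(O[Si](CC)(CC)CC)/C=C/C=C/C(=O)OCC | intermediate
21 | (2E,4E,6S)-6-methyl-6-[(triethylsilyl)oxy]octa-2,4-dienoic acid | CC[C@](C)(O[Si](CC)(CC)CC)/C=C/C=C/C(O)=O | intermediate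
22 | (1R,2S,8aR)-1,8a-dimethyl-6-oxo-1,2,6,7,8,8a-hexahydronaphthalen-2-yl (2E,4E,6S)-6-methyl-6-[(triethylsilyl)oxy]octa-2,4-dienoate | CC[C@](C)(O[Si](CC)(CC)CC)/C=C/C=C/C(=O)O[C@H]1C=CC2=CC(=O)CC[C@]2(C)[C@H]1C | intermediate
23 | sodium 6,7-enolate of 22 | [Na+].CC[C@](C)(O[Si](CC)(CC)CC)/C=C/C=C/C(=O)O[C@H]1C=CC2=CC([O-])=CC[C@]2(C)[C@H]1C | intermediate
24 | (1R,2S,7R,8aR)-7-hydroxy-1,8a-dimethyl-6-oxo-1,2,6,7,8,8a-hexahydronaphthalen-2-yl (2E,4E,6S)-6-methyl-6-[(triethylsilyl)oxy]octa-2,4-dienoate | CC[C@](C)(O[Si](CC)(CC)CC)/C=C/C=C/C(=O)O[C@H]1C=CC2=CC(=O)[C@H](O)C[C@]2(C)[C@H]1C | intermediate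
25 | (1R,2S,7R,8aR)-7-hydroxy-1,8a-dimethyl-6-oxo-1,2,6,7,8,8a-hexahydronaphthalen-2-yl (2E,4E,6S)-6-hydroxy-6-methylocta-2,4-dienoate | CC[C@](C)(O)/C=C/C=C/C(=O)O[C@H]1C=CC2=CC(=O)[C@H](O)C[C@]2(C)[C@H]1C | target

**Summary**
Total step count: 16.
Longest linear sequence: 11 steps (steps 1 to 8, then 14 to 16); the side-chain branch is 5 steps (9 to 13).

**Steps most likely to fail, with fallbacks**

Step 2 (cycloaddition). The silyl dienol ether may not survive the cationic Lewis acid, the trisubstituted enal may react slowly, or the ee may be low. The fallback sets out from 3 and 4 and comes back at 8. The two are heated without catalyst (toluene, 110 °C, sealed tube) to give the racemic endo cycloadduct F1. Wittig reaction with 6 gives the racemic enone F2, and [(Ph3P)CuH]6 reduction gives the racemic keto acetate F3. K2CO3 in MeOH gives the racemic allylic alcohol F4. Acylative kinetic resolution (Ac2O 0.55 equiv, (S)-2-phenyl-2,3-dihydrobenzo[d]imidazo[2,1-b]thiazole 5 mol %, i-Pr2NEt, CHCl3, 0 °C) then acetylates the (1R)-alcohol, by analogy with allylic and benzylic carbinols, and returns enantioenriched 8; the (1S)-alcohol stays behind.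

Step 14 (Mitsunobu inversion). Attack at C-2 is flanked by the C-1 methyl and is syn to the angular methyl, so elimination or no reaction is possible with the valuable acid. The fallback sets out from 13 and comes back at 22, and separates inversion from acylation. Mitsunobu reaction with the smaller, more acidic 4-nitrobenzoic acid (PPh3, DIAD, toluene) gives the inverted 4-nitrobenzoate F5. K2CO3 in MeOH gives the (6S)-alcohol F6. Yamaguchi acylation with 21 (2,4,6-trichlorobenzoyl chloride, Et3N, then 4-(dimethylamino)pyridine, toluene) proceeds with retention and gives 22.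

Step 15 (late hydroxylation). The base-sensitive allylic dienoate and the extended enolisable system may not tolerate enolate chemistry. The fallback sets out from 22 and comes back at 24, and replaces the enolate by a radical α'-acetoxylation. Mn(OAc)3 (toluene, 80 °C) gives the equatorial 7-acetoxy ketone F7 after equilibration. Brief methanolysis of this activated α-keto acetate (K2CO3 0.1 equiv, MeOH, −10 °C) gives 24.

**Further compounds**
F1 | step 2 | rac-(1R,4S,5R,6R)-4-[(tert-butyldimethylsilyl)oxy]-5-formyl-5,6-dimethylcyclohex-2-en-1-yl acetate (racemate, one enantiomer drawn) | CC(=O)O[C@@H]1C=C[C@H](O[Si](C)(C)C(C)(C)C)[C@](C)(C=O)[C@H]1C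
F2 | step 2 | rac-(1R,4S,5R,6R)-4-[(tert-butyldimethylsilyl)oxy]-5,6-dimethyl-5-[(1E)-3-oxobut-1-en-1-yl]cyclohex-2-en-1-yl acetate (racemate, one enantiomer drawn) | CC(=O)O[C@@H]1C=C[C@H](O[Si](C)(C)C(C)(C)C)[C@](C)(/C=C/C(C)=O)[C@H]1C
F3 | step 2 | rac-(1R,4S,5R,6R)-4-[(tert-butyldimethylsilyl)oxy]-5,6-dimethyl-5-(3-oxobutyl)cyclohex-2-en-1-yl acetate (racemate, one enantiomer drawn) | CC(=O)O[C@@H]1C=C[C@H](O[Si](C)(C)C(C)(C)C)[C@](C)(CCC(C)=O)[C@H]1C
F4 | step 2 | rac-(1R,4S,5R,6R)-4-[(tert-butyldimethylsilyl)oxy]-5,6-dimethyl-5-(3-oxobutyl)cyclohex-2-en-1-ol (racemate, one enantiomer drawn) | O[C@@H]1C=C[C@H](O[Si](C)(C)C(C)(C)C)[C@](C)(CCC(C)=O)[C@H]1C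
F5 | step 14 | (1R,2S,8aR)-1,8a-dimethyl-6-oxo-1,2,6,7,8,8a-hexahydronaphthalen-2-yl 4-nitrobenzoate | O=C(O[C@H]1C=CC2=CC(=O)CC[C@]2(C)[C@H]1C)c1ccc(cc1)[N+](=O)[O-]
F6 | step 14 | (4aR,5R,6S)-6-hydroxy-4a,5-dimethyl-4,4a,5,6-tetrahydronaphthalen-2(3H)-one | O[C@H]1C=CC2=CC(=O)CC[C@]2(C)[C@H]1C
F7 | step 15 | (1R,2S,7R,8aR)-7-acetoxy-1,8a-dimethyl-6-oxo-1,2,6,7,8,8a-hexahydronaphthalen-2-yl (2E,4E,6S)-6-methyl-6-[(triethylsilyl)oxy]octa-2,4-dienoate | CC[C@](C)(O[Si](CC)(CC)CC)/C=C/C=C/C(=O)O[C@H]1C=CC2=CC(=O)[C@H](OC(C)=O)C[C@]2(C)[C@H]1C
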